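The ten-membered carbocycle (C1 = isopropenyl carbon, numbered through C2H2, the C3–C4 epoxide, C5, C6H2, the C7–C8 epoxide and C9–OH to C10) is closed at C9–C10. The key step exploits the C8–C9(OH)–C10(O-acyl) array: with the C7–C8 epoxide retro-converted to an alkene, it is the adduct of a γ-oxyallyl metal and an aldehyde. An open-chain enal (C9)/aldehyde (C10) dialdehyde from (S)-carvone therefore undergoes a chromium-mediated pinacol-type cross coupling that sets C9, C10 and the Z C7=C8 alkene and leaves O9 silylated, O10 free. Two hydroxyl-controlled epoxidations and a double angeloylation finish the route.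

Key step: step 9

Remark: the locants C1–C10 defined above are kept for the open-chain intermediates; descriptors given for the ring compounds 14–19 refer to these locants.
Assumption: both C6 epimers of 3 converge in step 2, so only the expected trans isomer is drawn.

Step 1
Reactants: 1 (S)-(+)-carvone
Product: 3 (5R,6R)-6-hydroxy-2-methyl-5-(prop-1-en-2-yl)cyclohex-2-en-1-one, via potassium enolate 2 (not isolated)
Conditions: KN(SiMe3)2, THF, −78 °C; then 2-(phenylsulfonyl)-3-phenyloxaziridine, −78 °C; aq. NH4Cl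
Reagents that add atoms: 2-(phenylsulfonyl)-3-phenyloxaziridine, O=S(=O)(c1ccccc1)N1OC1c1ccccc1
Why: Kinetic deprotonation of the enone at C6 (the future C10) and enolate hydroxylation by the N-sulfonyloxaziridine (Davis oxidation), expected anti to the neighbouring isopropenyl group; the new carbinol centre is destroyed in step 2.

Step 2
Reactants: 3 (5R,6R)-6-hydroxy-2-methyl-5-(prop-1-en-2-yl)cyclohex-2-en-1-one
Product: 4 methyl (2Z,5R)-5-formyl-2,6-dimethylhepta-2,6-dienoate
Conditions: Pb(OAc)4, MeOH–benzene (1:1), 0 °C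
Reagents that add atoms: methanol, CO
Why: Criegee-type cleavage of the α-hydroxy ketone breaks the old ring bond between the future C5 and C10, giving the methyl ester at C5 and the aldehyde at C10; the ring-derived Z geometry of C3=C4 and the C1 stereocentre are carried over untouched.

Step 3
Reactants: 4 methyl (2Z,5R)-5-formyl-2,6-dimethylhepta-2,6-dienoate
Product: 5 methyl (2Z,5R)-5-(dimethoxymethyl)-2,6-dimethylhepta-2,6-dienoate
Conditions: HC(OMe)3, pyridinium p-toluenesulfonate (cat.), MeOH, rt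
Reagents that add atoms: trimethyl orthoformate, COC(OC)OC
Why: Acid-catalysed acetalisation masks the C10 aldehyde while C5 is elaborated; no stereocentre is touched.

Step 4
Reactants: 5 methyl (2Z,5R)-5-(dimethoxymethyl)-2,6-dimethylhepta-2,6-dienoate
Product: 6 (2Z,5R)-5-(dimethoxymethyl)-2,6-dimethylhepta-2,6-dien-1-ol
Conditions: i-Bu2AlH (2.5 equiv), CH2Cl2, −78 °C; aq. potassium sodium tartrate
Reagents that add atoms: none
Why: Hydride (1,2-) reduction of the conjugated ester to the allylic alcohol; acetal and Z alkene are inert.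

Step 5
Reactants: 6 (2Z,5R)-5-(dimethoxymethyl)-2,6-dimethylhepta-2,6-dien-1-ol
Product: 7 (2Z,5R)-5-(dimethoxymethyl)-2,6-dimethylhepta-2,6-dienal
Conditions: Dess–Martin periodinane, NaHCO3, CH2Cl2, 0 °C; used at once
Reagents that add atoms: none
Why: Buffered Dess–Martin oxidation should give the Z enal without acid- or base-mediated Z-to-E isomerisation.

Step 6
Reactants: 7 (2Z,5R)-5-(dimethoxymethyl)-2,6-dimethylhepta-2,6-dienal; 8 allylmagnesium bromide
Product: 9 (4S,5Z,8R)-8-(dimethoxymethyl)-5,9-dimethyldeca-1,5,9-trien-4-ol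
Conditions: (−)-Ipc2BOMe [from (+)-α-pinene], 8, Et2O, 0 °C to rt; then 7, −78 °C; aq. NaOH, H2O2
Reagents that add atoms: none
Why: Brown allylation: the B-allyldiisopinocampheylborane of the (+)-α-pinene series should add to the Si face of the aldehyde through a chair transition state under reagent control, setting C5 as S; the remote C1 centre has no influence.

Step 7
Reactants: 9 (4S,5Z,8R)-8-(dimethoxymethyl)-5,9-dimethyldeca-1,5,9-trien-4-ol; 10 methacrolein
Product: 11 (2E,5S,6Z,9R)-9-(dimethoxymethyl)-5-hydroxy-2,6,10-trimethylundeca-2,6,10-trienal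
Conditions: 10 (10 equiv), second-generation Hoveyda–Grubbs catalyst (5 mol %), CH2Cl2, 40 °C
Reagents that add atoms: none
Why: Olefin cross metathesis of the monosubstituted alkene with excess methacrolein should give the E enal, the isopropenyl and trisubstituted alkenes being too hindered to take part; the enal geometry is erased in step 9.

Step 8
Reactants: 11 (2E,5S,6Z,9R)-9-(dimethoxymethyl)-5-hydroxy-2,6,10-trimethylundeca-2,6,10-trienal
Product: 12 (2E,5S,6Z,9R)-5-hydroxy-2,6-dimethyl-9-(prop-1-en-2-yl)deca-2,6-dienedial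
Conditions: TsOH·H2O (cat.), THF–H2O (4:1), rt
Reagents that add atoms: water, O
Why: Mild acetal hydrolysis unveils the C10 aldehyde directly before use, limiting exposure of the α-isopropenyl aldehyde to epimerisation or double-bond migration.

Step 9
Reactants: 12 (2E,5S,6Z,9R)-5-hydroxy-2,6-dimethyl-9-(prop-1-en-2-yl)deca-2,6-dienedial
Product: 14 (1R,3Z,5S,7Z,9R,10S)-4,8-dimethyl-1-(prop-1-en-2-yl)-9-(triethylsilyloxy)cyclodeca-3,7-diene-5,10-diol, via siloxyallylchromium species 13 (not isolated)
Conditions: CrCl2 (5 equiv), Et3SiCl (1.5 equiv), DMF–THF, 25 °C, 12 added over 10 h to a final 2 mM; pH 7 buffer work-up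
Reagents that add atoms: chlorotriethylsilane, CC[Si](Cl)(CC)CC
Why: Chromium dichloride (divalent chromium) with Et3SiCl reduces only the conjugated C9 aldehyde, by two one-electron steps and O-silylation, to the γ-triethylsiloxyallylchromium 13 (trivalent chromium on C7, E enol ether from the s-trans enal), which adds through its oxygen-bearing terminus C9 to the C10 aldehyde in a six-membered chair (Zimmerman–Traxler) transition state. The closest known reactions are the chromium-mediated pinacol-type cross coupling of enals and enones with aldehydes, its intramolecular form on 2-methylene dicarbonyls, and Nozaki–Hiyama allylation macrocyclisations that close ten-membered germacrane rings. The ten-membered carbocycle closes by 10-exo-trig attack of C9 on the C10 carbonyl, the allylic transposition placing the new C7=C8 alkene inside the ring. C9 and C10 should be set anti (erythro, cis on the ring) by the E enol ether and the equatorial C1 substituent in the chair; C10 is set relative to C1 by Felkin–Anh addition with the isopropenyl group antiperiplanar to the forming bond, which leaves the C2 tether gauche as the ring needs; and the Z geometry of C7=C8 should follow from C6 sitting pseudo-axial on C7, which lets the six-atom tether with its Z C3=C4 alkene reach C10 and leads to the less strained Z,Z-cyclodeca-1,5-diene. The step needs chemoselectivity (enal over saturated aldehyde; the free C5–OH is tolerated by organochromium reagents), regioselectivity (bond at C9, not C7, since chromium prefers the carbon remote from oxygen) and ring closure over oligomerisation, the last secured by slow addition to high dilution; Et3SiCl is kept near one equivalent so that the C10 chromium alkoxide is only protonated on work-up, leaving O9 silylated and O10 free.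

Step 10
Reactants: 14 (1R,3Z,5S,7Z,9R,10S)-4,8-dimethyl-1-(prop-1-en-2-yl)-9-(triethylsilyloxy)cyclodeca-3,7-diene-5,10-diol
Product: 15 (1R,3S,4R,5S,7Z,9R,10S)-3,4-epoxy-4,8-dimethyl-1-(prop-1-en-2-yl)-9-(triethylsilyloxy)cyclodec-7-ene-5,10-diol
Conditions: mCPBA (1.05 equiv), NaHCO3, CH2Cl2, −20 to 0 °C
Reagents that add atoms: 3-chloroperbenzoic acid, O=C(OO)c1cccc(Cl)c1
Why: Hydroxyl-assisted Prilezhaev epoxidation: the free allylic C5–OH should make C3=C4 react ahead of the isopropenyl and the siloxy-deactivated C7=C8 alkenes, and, as with medium-ring Z-cycloalkenols, oxygen should arrive on the peripheral face with the C5–O bond pseudo-equatorial, giving the epoxide trans to O5.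

Step 11
Reactants: 15 (1R,3S,4R,5S,7Z,9R,10S)-3,4-epoxy-4,8-dimethyl-1-(prop-1-en-2-yl)-9-(triethylsilyloxy)cyclodec-7-ene-5,10-diol; 16 angelic acid
Product: 17 (1R,3S,4S,5S,7Z,9R,10S)-3,4-epoxy-4,8-dimethyl-1-(prop-1-en-2-yl)-9-(triethylsilyloxy)cyclodec-7-ene-5,10-diyl bis[(2Z)-2-methylbut-2-enoate]
Conditions: 16 (6 equiv), 2,4,6-trichlorobenzoyl chloride, Et3N, toluene, rt; then 15, 75 °C
Reagents that add atoms: none
Why: Yamaguchi esterification through the mixed anhydride acylates both free secondary hydroxyls (C5 and C10) in one operation, the DMAP-free protocol avoiding isomerisation of angelate to tiglate; O9 stays silylated.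

Step 12
Reactants: 17 (1R,3S,4S,5S,7Z,9R,10S)-3,4-epoxy-4,8-dimethyl-1-(prop-1-en-2-yl)-9-(triethylsilyloxy)cyclodec-7-ene-5,10-diyl bis[(2Z)-2-methylbut-2-enoate]
Product: 18 (1R,3S,4S,5S,7Z,9R,10S)-3,4-epoxy-9-hydroxy-4,8-dimethyl-1-(prop-1-en-2-yl)cyclodec-7-ene-5,10-diyl bis[(2Z)-2-methylbut-2-enoate]
Conditions: HF·pyridine, pyridine, THF, 0 °C
Reagents that add atoms: none
Why: Buffered fluoride desilylation frees the C9 hydroxyl under non-basic conditions, so the neighbouring C10 angelate should not migrate and the epoxide should survive.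

Step 13
Reactants: 18 (1R,3S,4S,5S,7Z,9R,10S)-3,4-epoxy-9-hydroxy-4,8-dimethyl-1-(prop-1-en-2-yl)cyclodec-7-ene-5,10-diyl bis[(2Z)-2-methylbut-2-enoate]
Product: 19 (1R,3S,4S,5S,7R,8S,9S,10S)-3,4:7,8-diepoxy-9-hydroxy-4,8-dimethyl-1-(prop-1-en-2-yl)cyclodecane-5,10-diyl bis[(2Z)-2-methylbut-2-enoate] (CNP0304877.1)
Conditions: VO(acac)2 (5 mol %), t-BuOOH (decane), CH2Cl2, 0 °C to rt
Reagents that add atoms: tert-butyl hydroperoxide, CC(C)(C)OO
Why: Vanadium-catalysed hydroxyl-directed epoxidation: the C9 vanadate ester should deliver oxygen to C7=C8 on the face syn to O9, as with Z-cycloalkenols, setting C7 (R) and C8 (S); the isopropenyl and angelate alkenes carry no directing hydroxyl and should stay intact.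

Compound list
1 | (S)-(+)-carvone | C=C(C)[C@H]1CC=C(C)C(=O)C1 | starting material
2 | potassium enolate of 1 (C6-deprotonated, not isolated) | C=C(C)[C@H]1CC=C(C)C([O-])=C1.[K+] | intermediate
3 | (5R,6R)-6-hydroxy-2-methyl-5-(prop-1-en-2-yl)cyclohex-2-en-1-one | C=C(C)[C@H]1CC=C(C)C(=O)[C@@H]1O | intermediate
4 | methyl (2Z,5R)-5-formyl-2,6-dimethylhepta-2,6-dienoate | C=C(C)[C@H](C=O)C/C=C(/C)C(=O)OC | intermediate
5 | methyl (2Z,5R)-5-(dimethoxymethyl)-2,6-dimethylhepta-2,6-dienoate | C=C(C)[C@H](C(OC)OC)C/C=C(/C)C(=O)OC | intermediate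
6 | (2Z,5R)-5-(dimethoxymethyl)-2,6-dimethylhepta-2,6-dien-1-ol | C=C(C)[C@H](C(OC)OC)C/C=C(/C)CO | intermediate
7 | (2Z,5R)-5-(dimethoxymethyl)-2,6-dimethylhepta-2,6-dienal | C=C(C)[C@H](C(OC)OC)C/C=C(/C)C=O | intermediate
8 | allylmagnesium bromide | C=CC[Mg]Br | starting material
9 | (4S,5Z,8R)-8-(dimethoxymethyl)-5,9-dimethyldeca-1,5,9-trien-4-ol | C=C(C)[C@H](C(OC)OC)C/C=C(/C)[C@@H](O)CC=C | intermediate
10 | methacrolein (2-methylprop-2-enal) | C=C(C)C=O | starting material
11 | (2E,5S,6Z,9R)-9-(dimethoxymethyl)-5-hydroxy-2,6,10-trimethylundeca-2,6,10-trienal | C=C(C)[C@H](C(OC)OC)C/C=C(/C)[C@@H](O)C/C=C(\C)C=O | intermediate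
12 | (2E,5S,6Z,9R)-5-hydroxy-2,6-dimethyl-9-(prop-1-en-2-yl)deca-2,6-dienedial | C=C(C)[C@H](C=O)C/C=C(/C)[C@@H](O)C/C=C(\C)C=O | intermediate
13 | γ-triethylsiloxyallylchromium dichloride from 12 (chromium on C7, E enol ether, not isolated) | C=C(C)[C@H](C=O)C/C=C(/C)[C@@H](O)CC([Cr](Cl)Cl)/C(C)=C/O[Si](CC)(CC)CC | intermediate
14 | (1R,3Z,5S,7Z,9R,10S)-4,8-dimethyl-1-(prop-1-en-2-yl)-9-(triethylsilyloxy)cyclodeca-3,7-diene-5,10-diol | C=C(C)[C@H]1C/C=C(/C)[C@@H](O)C/C=C(/C)[C@@H](O[Si](CC)(CC)CC)[C@H]1O | intermediate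
15 | (1R,3S,4R,5S,7Z,9R,10S)-3,4-epoxy-4,8-dimethyl-1-(prop-1-en-2-yl)-9-(triethylsilyloxy)cyclodec-7-ene-5,10-diol | C=C(C)[C@H]1C[C@@H]2O[C@]2(C)[C@@H](O)C/C=C(/C)[C@@H](O[Si](CC)(CC)CC)[C@H]1O | intermediate
16 | angelic acid [(2Z)-2-methylbut-2-enoic acid] | C/C=C(/C)C(=O)O | starting material
17 | (1R,3S,4S,5S,7Z,9R,10S)-3,4-epoxy-4,8-dimethyl-1-(prop-1-en-2-yl)-9-(triethylsilyloxy)cyclodec-7-ene-5,10-diyl bis[(2Z)-2-methylbut-2-enoate] | C=C(C)[C@H]1C[C@@H]2O[C@]2(C)[C@@H](OC(=O)/C(C)=C\C)C/C=C(/C)[C@@H](O[Si](CC)(CC)CC)[C@H]1OC(=O)/C(C)=C\C | intermediate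
18 | (1R,3S,4S,5S,7Z,9R,10S)-3,4-epoxy-9-hydroxy-4,8-dimethyl-1-(prop-1-en-2-yl)cyclodec-7-ene-5,10-diyl bis[(2Z)-2-methylbut-2-enoate] | C=C(C)[C@H]1C[C@@H]2O[C@]2(C)[C@@H](OC(=O)/C(C)=C\C)C/C=C(/C)[C@@H](O)[C@H]1OC(=O)/C(C)=C\C | intermediate
19 | (1R,3S,4S,5S,7R,8S,9S,10S)-3,4:7,8-diepoxy-9-hydroxy-4,8-dimethyl-1-(prop-1-en-2-yl)cyclodecane-5,10-diyl bis[(2Z)-2-methylbut-2-enoate] (CNP0304877.1) | C=C(C)[C@H]1C[C@@H]2O[C@]2(C)[C@@H](OC(=O)/C(C)=C\C)C[C@H]2O[C@@]2(C)[C@@H](O)[C@H]1OC(=O)/C(C)=C\C | target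

Total step count: 13. Longest linear sequence: 13 steps, from (S)-carvone 1 to 19.

Steps most likely to fail

Step 9. The siloxyallylchromium may bond through C7 (eight-membered ring) or couple intermolecularly, the C7=C8 alkene or the C9/C10 pair may form with the wrong geometry or relative configuration, and silyl transfer to O5 or O10 may erase the O9/O10 differentiation. The fallback keeps the ring bond but changes the allyl donor and fixes the O9 substituent as an ether before ring closure. It uses the γ-alkoxyallylchromium obtained by iodotrimethylsilane ionisation of an α,β-unsaturated acetal, a reagent class known for erythro-selective aldehyde additions at −30 °C. It sets out from 9: acetal hydrolysis (TsOH·H2O, THF–H2O) should give the hydroxy aldehyde (2R,4Z,6S)-6-hydroxy-5-methyl-2-(prop-1-en-2-yl)nona-4,8-dienal F1. Separately, 10 and 4-methoxybenzyl alcohol (acid catalysis, water removal) give methacrolein bis(4-methoxybenzyl) acetal F2. Cross metathesis of F1 with F2 (second-generation Hoveyda–Grubbs catalyst) should give the unsaturated acetal aldehyde F3. Me3SiI and CrCl2 in THF at −30 °C under high dilution (C5–OH silylated in the flask and freed on work-up) should close the ring at C9–C10 to the 9-O-(4-methoxybenzyl) analogue of 14, F4. mCPBA then gives its C3–C4 epoxide F5 and Yamaguchi bis-angeloylation the diester F6. DDQ (CH2Cl2, pH 7 buffer) removes the benzyl ether and the sequence comes back to the route at 18.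

Step 10. Facial selectivity of the peracid on the flexible ten-membered ring may be poor, or C7=C8 and the isopropenyl group may be epoxidised competitively. The fallback installs the C3–C4 epoxide on the open chain, where A(1,3) strain in the Z allylic alcohol makes hydroxyl-syn (threo) peracid delivery reliable and gives the same 3S,4R,5S arrangement. It sets out from 9: mCPBA (NaHCO3, CH2Cl2, 0 °C) should give the C3–C4 epoxide of 9, F7. Cross metathesis with 10 as in step 7 gives the epoxy enal F8, and buffered acetal cleavage (LiBF4, wet MeCN) the epoxy dialdehyde F9. The chromium dichloride/Et3SiCl ring closure of step 9 then returns the sequence to the route at 15.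

Step 13. Vanadium delivery may show poor facial selectivity on the ring, or the C10 angelate may migrate to O9 under the Lewis-acidic conditions. The fallback replaces substrate control by reagent control: Sharpless epoxidation with Ti(OiPr)4, L-(+)-diisopropyl tartrate and t-BuOOH (4 Å sieves, CH2Cl2, −20 °C). For the C9 configuration of 18 the L-(+)-tartrate is the matched ligand, and secondary allylic alcohols give erythro epoxy alcohols under these conditions, which is the C7–C9 relationship required. It sets out from 18 and comes back at 19 without any new compound (F0).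

Further compounds
F1 | step 9 | (2R,4Z,6S)-6-hydroxy-5-methyl-2-(prop-1-en-2-yl)nona-4,8-dienal | C=C(C)[C@H](C=O)C/C=C(/C)[C@@H](O)CC=C
F2 | step 9 | methacrolein bis(4-methoxybenzyl) acetal | C=C(C)C(OCc1ccc(OC)cc1)OCc1ccc(OC)cc1
F3 | step 9 | (2R,4Z,6S,8E)-6-hydroxy-10,10-bis[(4-methoxyphenyl)methoxy]-5,9-dimethyl-2-(prop-1-en-2-yl)deca-4,8-dienal | C=C(C)[C@H](C=O)C/C=C(/C)[C@@H](O)C/C=C(\C)C(OCc1ccc(OC)cc1)OCc1ccc(OC)cc1
F4 | step 9 | (1R,3Z,5S,7Z,9R,10S)-9-[(4-methoxyphenyl)methoxy]-4,8-dimethyl-1-(prop-1-en-2-yl)cyclodeca-3,7-diene-5,10-diol | C=C(C)[C@H]1C/C=C(/C)[C@@H](O)C/C=C(/C)[C@@H](OCc2ccc(OC)cc2)[C@H]1O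
F5 | step 9 | (1R,3S,4R,5S,7Z,9R,10S)-3,4-epoxy-9-[(4-methoxyphenyl)methoxy]-4,8-dimethyl-1-(prop-1-en-2-yl)cyclodec-7-ene-5,10-diol | C=C(C)[C@H]1C[C@@H]2O[C@]2(C)[C@@H](O)C/C=C(/C)[C@@H](OCc3ccc(OC)cc3)[C@H]1O
F6 | step 9 | (1R,3S,4S,5S,7Z,9R,10S)-3,4-epoxy-9-[(4-methoxyphenyl)methoxy]-4,8-dimethyl-1-(prop-1-en-2-yl)cyclodec-7-ene-5,10-diyl bis[(2Z)-2-methylbut-2-enoate] | C=C(C)[C@H]1C[C@@H]2O[C@]2(C)[C@@H](OC(=O)/C(C)=C\C)C/C=C(/C)[C@@H](OCc3ccc(OC)cc3)[C@H]1OC(=O)/C(C)=C\C
F7 | step 10 | C3–C4 epoxide of 9 (3S,4R,5S; threo) | C=C(C)[C@H](C(OC)OC)C[C@@H]1O[C@]1(C)[C@@H](O)CC=C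
F8 | step 10 | C3–C4 epoxide of 11 (3S,4R,5S) | C=C(C)[C@H](C(OC)OC)C[C@@H]1O[C@]1(C)[C@@H](O)C/C=C(\C)C=O
F9 | step 10 | C3–C4 epoxide of 12 (3S,4R,5S) | C=C(C)[C@H](C=O)C[C@@H]1O[C@]1(C)[C@@H](O)C/C=C(\C)C=O
F0 | step 13 | none | none
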